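**Strategy**

Numbering the benzene ring from the carboxyl carbon (C1; C2 hydroxyl, C4 methoxy, C6 side chain, whose carbons are C1' and C2'), the two carbon substituents sit on adjacent ring carbons C6 and C1, and C1 is flanked by the C2 oxygen. That 1,2,3-pattern is the imprint of an aryne, so C6–C1' and C1–CO2H are disconnected together. In one operation, 3,5-dimethoxybenzyne, released from ortho-lithiated 1-fluoro-3,5-dimethoxybenzene, takes up the C1'-lithiated lithium alkoxide made from (R)-1-chlorotridecan-2-ol, and the aryllithium so formed is carboxylated and the alkoxide acetylated. The C2' stereocentre comes from (R)-epichlorohydrin; chelation-directed demethylation at C2 ends the route.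

Key step: step 2

Remark: reagents made and consumed in solution (the Grignard reagent, the lithiated species, the aryne) are counted as non-isolated intermediates of the step that uses them, so each step ends at an isolated compound.

Remark: the dilithio reagent 8 has the same spatial arrangement at C2 as chlorohydrin 4; its formal descriptor reads S only because lithium lowers the CIP rank of C1.

**Route**

Step 1
Reactants: 1 1-bromodecane; 2 (R)-epichlorohydrin
Product: 4 (2R)-1-chlorotridecan-2-ol, via decylmagnesium bromide 3 (not isolated)
Conditions: Mg, THF, 25–50 °C; then CuI (10 mol%), 2, THF, −40 °C, 2 h; cold 1 M HCl quench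
Reagents that add atoms: none
Why: Copper-catalysed Grignard opening of a terminal epoxide (SN2 at the unsubstituted oxirane CH2, faster than displacement of chloride at low temperature) leaves the C–O bond of the stereocentre untouched, so the (R) configuration of 2 is carried into 4 with the same descriptor.

Step 2
Reactants: 4 (2R)-1-chlorotridecan-2-ol; 5 1-fluoro-3,5-dimethoxybenzene; 6 carbon dioxide
Product: 13 2-[(2R)-2-acetoxytridecyl]-4,6-dimethoxybenzoic acid, via lithium chloro-alkoxide 7 (not isolated), via dilithio reagent 8 (not isolated), via lithiated fluoroarene 9 (not isolated), via 3,5-dimethoxybenzyne 10 (not isolated), via aryllithium alkoxide 11 (not isolated), via dilithium hydroxy-acid salt 12 (not isolated)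
Conditions: (a) 4 (1.5 equiv), n-BuLi (1.5 equiv), THF, −78 °C; lithium 4,4'-di-tert-butylbiphenylide (LiDBB, 3.0 equiv, to a faint persistent green), THF, −78 °C; (b) 5 (1.0 equiv), s-BuLi (0.98 equiv), THF, −78 °C, 1 h; (c) solution (a) into (b) by cold cannula, −78 → −45 °C; (d) CO2 gas, −78 °C, then Ar purge; (e) Ac2O (6 equiv), DMAP (0.2 equiv), −78 °C → rt; H2O, then 1 M HCl to pH 2
Reagents that add atoms: acetic anhydride, CC(=O)OC(C)=O
Why: Alkoxide 7 is reduced at its C–Cl bond by two electron transfers from LiDBB to give the β-oxido alkyllithium 8, while s-BuLi removes the ring proton of 5 that lies between fluorine and a methoxy group to give 9, which is stable at −78 °C and loses LiF only on warming to release aryne 10. The primary carbanion of 8 adds to the aryne carbon remote from the neighbouring methoxy group (bond C6–C1'), which leaves aryllithium 11 with its lithium ortho to that oxygen, and 11 is carboxylated by CO2 (bond C1–carboxyl) to give 12; Ac2O then acylates the alkoxide, or its CO2 adduct with loss of CO2 under DMAP catalysis, before any acid is added, so that the hydroxy acid is never free to lactonise. The closest known reaction type is the aryne three-component coupling in which an ortho-lithiated fluoroarene, an alkyl Grignard or alkyllithium reagent and CO2 are joined, combined with the known reductive lithiation of chlorohydrin alkoxides to β-oxido alkyllithiums. No ring is closed and no stereocentre is formed: C2' takes no part in any bond change and keeps the arrangement it has in 4. The step needs site selectivity in the lithiation (fluorine acidifies its ortho proton more than methoxy does, and an arene lithiated between the two methoxy groups cannot eliminate), regioselectivity in the addition (the inductively withdrawing, lithium-binding methoxy group beside the triple bond directs the carbanion to the far carbon) and attack through carbon, not oxygen (the C–Li carbon of 8 is by far its more nucleophilic site). Its main hazard, loss of lithium oxide from 8 to give 1-tridecene during the warm-up that LiF loss requires, is met by the poor leaving-group ability of oxide, by an excess of 8, by holding the mixture no higher than −45 °C, and by titrating the LiDBB so that no radical anion reaches the aryl fluoride.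

Step 3
Reactants: 13 2-[(2R)-2-acetoxytridecyl]-4,6-dimethoxybenzoic acid
Product: 14 2-[(2R)-2-acetoxytridecyl]-6-hydroxy-4-methoxybenzoic acid (target)
Conditions: BCl3 (1 M in CH2Cl2, 3 equiv), CH2Cl2, −78 → 0 °C; ice-cold 1 M HCl
Reagents that add atoms: none
Why: Boron trichloride is held between the carboxyl group and the adjacent C2 methoxy oxygen, and chloride removes that methyl group as chloromethane (chelation-directed ortho-demethylation of an o-methoxy aryl carbonyl compound), while the unchelated C4 methyl ether and the secondary acetate should be untouched at low temperature.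

**Compound list**

1 | 1-bromodecane | CCCCCCCCCCBr | starting material
2 | (R)-epichlorohydrin, (2R)-2-(chloromethyl)oxirane | ClC[C@H]1CO1 | starting material
3 | decylmagnesium bromide | CCCCCCCCCC[Mg]Br | intermediate
4 | (2R)-1-chlorotridecan-2-ol | CCCCCCCCCCC[C@H](CCl)O | intermediate
5 | 1-fluoro-3,5-dimethoxybenzene | COc1cc(F)cc(OC)c1 | starting material
6 | carbon dioxide | O=C=O | starting material
7 | lithium (2R)-1-chlorotridecan-2-olate | CCCCCCCCCCC[C@H](CCl)O[Li] | intermediate
8 | lithium (2S)-1-lithiotridecan-2-olate (dilithio reagent, geometry of 4 retained) | CCCCCCCCCCC[C@H](C[Li])O[Li] | intermediate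
9 | (2-fluoro-4,6-dimethoxyphenyl)lithium | [Li]c1c(F)cc(OC)cc1OC | intermediate
10 | 3,5-dimethoxybenzyne (1,2-didehydro-3,5-dimethoxybenzene) | COC1=CC(OC)=CC#C1 | intermediate
11 | lithium (2R)-1-(2-lithio-3,5-dimethoxyphenyl)tridecan-2-olate | CCCCCCCCCCC[C@H](Cc1cc(OC)cc(OC)c1[Li])O[Li] | intermediate
12 | dilithium salt of 2-[(2R)-2-hydroxytridecyl]-4,6-dimethoxybenzoic acid (lithium carboxylate, lithium alkoxide) | CCCCCCCCCCC[C@H](Cc1cc(OC)cc(OC)c1C(=O)O[Li])O[Li] | intermediate
13 | 2-[(2R)-2-acetoxytridecyl]-4,6-dimethoxybenzoic acid | CCCCCCCCCCC[C@H](Cc1cc(OC)cc(OC)c1C(=O)O)OC(C)=O | intermediate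
14 | 2-[(2R)-2-acetoxytridecyl]-6-hydroxy-4-methoxybenzoic acid | CCCCCCCCCCC[C@H](Cc1cc(OC)cc(O)c1C(=O)O)OC(C)=O | target

**Step count and risks**

Total step count: 3. Longest linear sequence: 3 steps (1 and 2 → 4 → 13 → 14).

Steps most likely to fail:

1. Step 2. What may go wrong: loss of lithium oxide from the β-oxido alkyllithium (β-elimination to the terminal alkene) may outrun LiF loss from the lithiated fluoroarene in the temperature window where the aryne forms. The aryne may also be consumed by the aryllithiums present, and ring closure to the lactone may compete during the acetylation. The fallback makes the C6–C1' bond by epoxide opening and the C1–carboxyl bond by bromine–lithium exchange, all known chemistry. It sets out from 4. Powdered NaOH in Et2O at rt closes the ring to (2R)-2-undecyloxirane F1. 1-Bromo-3,5-dimethoxybenzene and Mg in THF give 3,5-dimethoxyphenylmagnesium bromide F2, which opens F1 at its CH2 group under CuI catalysis at −30 °C to give (2R)-1-(3,5-dimethoxyphenyl)tridecan-2-ol F3. NBS in MeCN at 0 °C should brominate the ring carbon between the side chain and a methoxy group (para to the other methoxy group), giving (2R)-1-(2-bromo-3,5-dimethoxyphenyl)tridecan-2-ol F4. n-BuLi (1 equiv, for the O–H) and then t-BuLi (2 equiv, bromine–lithium exchange) in THF at −78 °C deliver the aryllithium alkoxide 11, where the route is rejoined (CO2, then Ac2O, as in step 2, to 13).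

2. Step 3. What may go wrong: loss of acetic acid with closure to the dihydroisocoumarin lactone under the Lewis acid, or incomplete discrimination between the two methyl ethers. The fallback masks the acid as an ester that can be removed without touching the acetate. It sets out from 13. Allyl bromide and K2CO3 in DMF at rt give prop-2-en-1-yl 2-[(2R)-2-acetoxytridecyl]-4,6-dimethoxybenzoate F5. BCl3 in CH2Cl2 at −78 → −20 °C, now directed by the ester carbonyl, gives prop-2-en-1-yl 2-[(2R)-2-acetoxytridecyl]-6-hydroxy-4-methoxybenzoate F6. Pd(PPh3)4 (zerovalent palladium, catalytic) with morpholine in THF at rt removes the allyl group and returns to the route at 14.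

3. Step 1. What may go wrong: attack of the organocopper at the chloromethyl carbon, halide opening of the epoxide by magnesium halide, or premature closure of the chloro alkoxide to an epoxide that takes up a second equivalent of the Grignard reagent. The fallback changes the carbon nucleophile. It sets out from 2. 1-Decyne is lithiated with n-BuLi in THF at −78 °C, BF3·OEt2 is added, and the alkynyl species opens 2 at the oxirane CH2 to give (2R)-1-chlorotridec-4-yn-2-ol F7. Hydrogenation (H2, 1 atm, PtO2, EtOAc, rt) saturates the triple bond without touching the primary chloride and returns to the route at 4.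

**Further compounds**

F1 | step 2 | (2R)-2-undecyloxirane | CCCCCCCCCCC[C@@H]1CO1
F2 | step 2 | 3,5-dimethoxyphenylmagnesium bromide | COc1cc(OC)cc([Mg]Br)c1
F3 | step 2 | (2R)-1-(3,5-dimethoxyphenyl)tridecan-2-ol | CCCCCCCCCCC[C@H](Cc1cc(OC)cc(OC)c1)O
F4 | step 2 | (2R)-1-(2-bromo-3,5-dimethoxyphenyl)tridecan-2-ol | CCCCCCCCCCC[C@H](Cc1cc(OC)cc(OC)c1Br)O
F5 | step 3 | prop-2-en-1-yl 2-[(2R)-2-acetoxytridecyl]-4,6-dimethoxybenzoate | CCCCCCCCCCC[C@H](Cc1cc(OC)cc(OC)c1C(=O)OCC=C)OC(C)=O
F6 | step 3 | prop-2-en-1-yl 2-[(2R)-2-acetoxytridecyl]-6-hydroxy-4-methoxybenzoate | CCCCCCCCCCC[C@H](Cc1cc(OC)cc(O)c1C(=O)OCC=C)OC(C)=O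
F7 | step 1 | (2R)-1-chlorotridec-4-yn-2-ol | CCCCCCCCC#CC[C@H](CCl)O
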